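## Retrosynthetic overview

- The target comes from global desilylation of its tetrasilyl ether, whose (Z)-ylidene lactone arises by dehydration of a γ-(1-hydroxyalkyl)butenolide.
- Key C–C bond (lactone C-5 to the polyene terminus): vinylogous Mukaiyama aldol between the 2-silyloxyfuran of the western half and the C22 tetraenynal of the eastern half.
- Eastern aldehyde: enol triflate of silylated actinol, Sonogashira coupling with (E)-3-methylpent-2-en-4-yn-1-ol, then C4 Horner–Wadsworth–Emmons and C3 Wittig extensions.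
- Western half: the same triflate is converted to an allylic alcohol, then a syn epoxide (Sharpless), an epoxy alkyne, a trans-diol (hydrolysis with inversion at the methyl-bearing carbon), an (E)-vinylstannane, and finally Stille-coupled with 3-bromobutenolide.
- Rings: both six-membered rings come intact from (4R,6R)-actinol and the lactone ring from furan-2(5H)-one; only a transient oxirane is made and opened.

Assumption and abbreviations: the target is taken exactly as drawn; carotenoid locants (C-3, C-5, C-6, C-7) are used in the explanations only; TBS = tert-butyldimethylsilyl, TMS = trimethylsilyl, TIPS = triisopropylsilyl.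

## Route

Step 1
Reactants: 1 (4R,6R)-4-hydroxy-2,2,6-trimethylcyclohexan-1-one (actinol)
Product: 2 (4R,6R)-4-(TBS-oxy)-2,2,6-trimethylcyclohexan-1-one
Conditions: TBSCl, imidazole, DMF, 23 °C
Reagents that add atoms: tert-butyldimethylsilyl chloride, CC(C)(C)[Si](C)(C)Cl
Why: Silyl ether formation masks the only hydroxyl and touches no stereocentre.

Step 2
Reactants: 2 (4R,6R)-4-(TBS-oxy)-2,2,6-trimethylcyclohexan-1-one
Product: 4 (4R)-4-(TBS-oxy)-2,6,6-trimethylcyclohex-1-en-1-yl trifluoromethanesulfonate, via lithium enolate 3 (not isolated)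
Conditions: LiN(i-Pr)2, THF, −78 °C; then PhNTf2, −78 to 0 °C
Reagents that add atoms: N-phenylbis(trifluoromethanesulfonimide), O=S(=O)(N(c1ccccc1)S(=O)(=O)C(F)(F)F)C(F)(F)F
Why: Enolisation and O-triflation (enol triflate formation) can occur only toward the single α-CH, so one regioisomer forms, the methyl-bearing stereocentre is erased on purpose and the carbinol centre is untouched.

Step 3
Reactants: 4 (4R)-4-(TBS-oxy)-2,6,6-trimethylcyclohex-1-en-1-yl trifluoromethanesulfonate; 5 (2E)-3-methylpent-2-en-4-yn-1-ol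
Product: 6 (2E)-5-[(4R)-4-(TBS-oxy)-2,6,6-trimethylcyclohex-1-en-1-yl]-3-methylpent-2-en-4-yn-1-ol
Conditions: Pd(PPh3)4 (5 mol%), CuI (10 mol%), Et3N, DMF, 50 °C
Reagents that add atoms: none
Why: Sonogashira coupling of an alkenyl triflate with a terminal alkyne keeps the E geometry that comes with the enynol.

Step 4
Reactants: 6 (2E)-5-[(4R)-4-(TBS-oxy)-2,6,6-trimethylcyclohex-1-en-1-yl]-3-methylpent-2-en-4-yn-1-ol
Product: 7 (2E)-5-[(4R)-4-(TBS-oxy)-2,6,6-trimethylcyclohex-1-en-1-yl]-3-methylpent-2-en-4-ynal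
Conditions: MnO2, CH2Cl2, 23 °C
Reagents that add atoms: none
Why: Allylic oxidation with MnO2 stops at the enal and leaves the silyl ether, alkyne and E-alkene alone.

Step 5
Reactants: 7 (2E)-5-[(4R)-4-(TBS-oxy)-2,6,6-trimethylcyclohex-1-en-1-yl]-3-methylpent-2-en-4-ynal; 8 ethyl (2E)-4-(diethoxyphosphoryl)but-2-enoate
Product: 10 ethyl (2E,4E,6E)-9-[(4R)-4-(TBS-oxy)-2,6,6-trimethylcyclohex-1-en-1-yl]-7-methylnona-2,4,6-trien-8-ynoate, via lithiated phosphonate 9 (not isolated)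
Conditions: LiN(SiMe3)2, THF, −78 °C; then 7, −78 to 0 °C
Reagents that add atoms: none
Why: Horner–Wadsworth–Emmons olefination with the vinylogous phosphonate gives the new alkene E under thermodynamic control, the minor Z isomer being removed by chromatography.

Step 6
Reactants: 10 ethyl (2E,4E,6E)-9-[(4R)-4-(TBS-oxy)-2,6,6-trimethylcyclohex-1-en-1-yl]-7-methylnona-2,4,6-trien-8-ynoate
Product: 11 (2E,4E,6E)-9-[(4R)-4-(TBS-oxy)-2,6,6-trimethylcyclohex-1-en-1-yl]-7-methylnona-2,4,6-trien-8-yn-1-ol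
Conditions: i-Bu2AlH (2.2 equiv), CH2Cl2, −78 °C
Reagents that add atoms: none
Why: Hydride reduction of the conjugated ester goes 1,2 at low temperature and gives the allylic alcohol without touching the polyenyne.

Step 7
Reactants: 11 (2E,4E,6E)-9-[(4R)-4-(TBS-oxy)-2,6,6-trimethylcyclohex-1-en-1-yl]-7-methylnona-2,4,6-trien-8-yn-1-ol
Product: 12 (2E,4E,6E)-9-[(4R)-4-(TBS-oxy)-2,6,6-trimethylcyclohex-1-en-1-yl]-7-methylnona-2,4,6-trien-8-ynal
Conditions: MnO2, CH2Cl2, 23 °C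
Reagents that add atoms: none
Why: Allylic oxidation with MnO2 is selective for the polyenylic primary alcohol.

Step 8
Reactants: 12 (2E,4E,6E)-9-[(4R)-4-(TBS-oxy)-2,6,6-trimethylcyclohex-1-en-1-yl]-7-methylnona-2,4,6-trien-8-ynal; 13 2-(triphenylphosphoranylidene)propanal
Product: 14 (2E,4E,6E,8E)-11-[(4R)-4-(TBS-oxy)-2,6,6-trimethylcyclohex-1-en-1-yl]-2,9-dimethylundeca-2,4,6,8-tetraen-10-ynal
Conditions: toluene, 90 °C
Reagents that add atoms: none
Why: Wittig olefination with a stabilised formyl ylide gives the (E)-2-methyl enal directly, and the α-branched product aldehyde is too unreactive to homologate a second time.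

Step 9
Reactants: 4 (4R)-4-(TBS-oxy)-2,6,6-trimethylcyclohex-1-en-1-yl trifluoromethanesulfonate
Product: 15 methyl (4R)-4-(TBS-oxy)-2,6,6-trimethylcyclohex-1-ene-1-carboxylate
Conditions: Pd(OAc)2 (5 mol%), PPh3, CO (1 atm), MeOH, Et3N, DMF, 60 °C
Reagents that add atoms: carbon monoxide, [C-]#[O+]; methanol, CO
Why: Palladium-catalysed alkoxycarbonylation of the enol triflate installs C-7 as an ester.

Step 10
Reactants: 15 methyl (4R)-4-(TBS-oxy)-2,6,6-trimethylcyclohex-1-ene-1-carboxylate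
Product: 16 [(4R)-4-(TBS-oxy)-2,6,6-trimethylcyclohex-1-en-1-yl]methanol
Conditions: i-Bu2AlH (2.2 equiv), CH2Cl2, −78 to 0 °C
Reagents that add atoms: none
Why: Ester reduction with the aluminium hydride gives the primary allylic alcohol needed to direct the epoxidation.

Step 11
Reactants: 16 [(4R)-4-(TBS-oxy)-2,6,6-trimethylcyclohex-1-en-1-yl]methanol
Product: 17 [(1S,4S,6S)-4-(TBS-oxy)-2,2,6-trimethyl-7-oxabicyclo[4.1.0]heptan-1-yl]methanol (oxirane oxygen cis to the silyloxy group)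
Conditions: Ti(O-i-Pr)4 (0.5 equiv), L-(+)-diethyl tartrate (0.6 equiv), t-BuOOH, 4 Å molecular sieves, CH2Cl2, −20 °C
Reagents that add atoms: tert-butyl hydroperoxide, CC(C)(C)OO
Why: Sharpless asymmetric epoxidation with the L-(+)-tartrate delivers oxygen under reagent control to the face that makes the hydroxymethyl-bearing carbon S, which here is the face cis to the silyloxy group.

Step 12
Reactants: 17 [(1S,4S,6S)-4-(TBS-oxy)-2,2,6-trimethyl-7-oxabicyclo[4.1.0]heptan-1-yl]methanol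
Product: 18 (1R,4S,6S)-4-(TBS-oxy)-2,2,6-trimethyl-7-oxabicyclo[4.1.0]heptane-1-carbaldehyde
Conditions: SO3·pyridine, DMSO, Et3N, CH2Cl2, 0 °C
Reagents that add atoms: none
Why: Parikh–Doering oxidation is non-acidic, so the tetrasubstituted oxirane survives, and the aldehyde has no α-hydrogen to epimerise.

Step 13
Reactants: 18 (1R,4S,6S)-4-(TBS-oxy)-2,2,6-trimethyl-7-oxabicyclo[4.1.0]heptane-1-carbaldehyde
Product: 19 tert-butyl{[(1S,4S,6S)-1-ethynyl-2,2,6-trimethyl-7-oxabicyclo[4.1.0]heptan-4-yl]oxy}dimethylsilane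
Conditions: dimethyl (1-diazo-2-oxopropyl)phosphonate, K2CO3, MeOH, 0 to 23 °C
Reagents that add atoms: dimethyl (1-diazo-2-oxopropyl)phosphonate, CC(=O)C(=[N+]=[N-])P(=O)(OC)OC
Why: Ohira–Bestmann (Seyferth–Gilbert) homologation turns the non-enolisable aldehyde into the terminal alkyne under mild carbonate conditions that spare the oxirane and silyl ether.

Step 14
Reactants: 19 tert-butyl{[(1S,4S,6S)-1-ethynyl-2,2,6-trimethyl-7-oxabicyclo[4.1.0]heptan-4-yl]oxy}dimethylsilane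
Product: 20 (1S,2R,4S)-4-(TBS-oxy)-1-ethynyl-2,6,6-trimethylcyclohexane-1,2-diol (trans-diol; 1-OH cis and 2-OH trans to the silyloxy group)
Conditions: HClO4 (cat., dilute), THF–H2O 3:1, 0 °C
Reagents that add atoms: water, O
Why: Acid-catalysed epoxide hydrolysis puts water on the methyl-bearing carbon (C-5) anti to the oxirane oxygen, because the other carbon is neopentyl and carries the electron-withdrawing ethynyl group and because this is the trans-diaxial (Fürst–Plattner) mode, so C-5 is inverted and the C-6 oxygen stays cis to the silyloxy group.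

Step 15
Reactants: 20 (1S,2R,4S)-4-(TBS-oxy)-1-ethynyl-2,6,6-trimethylcyclohexane-1,2-diol
Product: 21 (1S,2R,4S)-4-(TBS-oxy)-1-ethynyl-2,6,6-trimethyl-1,2-bis(TMS-oxy)cyclohexane
Conditions: Me3SiOTf, 2,6-lutidine, CH2Cl2, −78 to 0 °C
Reagents that add atoms: trimethylsilyl trifluoromethanesulfonate, C[Si](C)(C)OS(=O)(=O)C(F)(F)F
Why: Silyl ether formation with the small, very reactive silyl triflate caps both hindered tertiary hydroxyls so that no free hydroxyl reaches the Lewis-acid and sulfonylation steps.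

Step 16
Reactants: 21 (1S,2R,4S)-4-(TBS-oxy)-1-ethynyl-2,6,6-trimethyl-1,2-bis(TMS-oxy)cyclohexane
Product: 22 (1R,2R,4S)-4-(TBS-oxy)-2,6,6-trimethyl-1-[(E)-2-(tributylstannyl)ethenyl]-1,2-bis(TMS-oxy)cyclohexane
Conditions: Bu3SnH, PdCl2(PPh3)2 (2 mol%), THF, 0 to 23 °C
Reagents that add atoms: tributyltin hydride, CCCC[SnH](CCCC)CCCC
Why: Palladium-catalysed hydrostannation adds H and Sn syn across the alkyne with tin at the unhindered terminus, giving the (E)-alkenylstannane.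

Step 17
Reactants: 23 furan-2(5H)-one
Product: 25 3-bromofuran-2(5H)-one, via trans-dibromolactone 24 (not isolated)
Conditions: Br2, CH2Cl2, 40 °C; then Et3N, 0 °C
Reagents that add atoms: bromine, BrBr
Why: Bromine addition followed by E1cB dehydrobromination (loss of the acidic α-hydrogen and the β-bromide) gives the α-bromobutenolide.

Step 18
Reactants: 22 (1R,2R,4S)-4-(TBS-oxy)-2,6,6-trimethyl-1-[(E)-2-(tributylstannyl)ethenyl]-1,2-bis(TMS-oxy)cyclohexane; 25 3-bromofuran-2(5H)-one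
Product: 26 3-{(E)-2-[(1R,2R,4S)-4-(TBS-oxy)-2,6,6-trimethyl-1,2-bis(TMS-oxy)cyclohexyl]ethenyl}furan-2(5H)-one
Conditions: Pd2(dba)3 (2.5 mol%), AsPh3 (20 mol%), CuI (10 mol%), NMP, 40 °C
Reagents that add atoms: none
Why: Stille coupling of the alkenylstannane with the α-bromo enoate keeps the E geometry and runs under neutral conditions that spare the silyl ethers and the lactone.

Step 19
Reactants: 26 3-{(E)-2-[(1R,2R,4S)-4-(TBS-oxy)-2,6,6-trimethyl-1,2-bis(TMS-oxy)cyclohexyl]ethenyl}furan-2(5H)-one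
Product: 27 triisopropyl[(3-{(E)-2-[(1R,2R,4S)-4-(TBS-oxy)-2,6,6-trimethyl-1,2-bis(TMS-oxy)cyclohexyl]ethenyl}furan-2-yl)oxy]silane
Conditions: i-Pr3SiOTf, Et3N, CH2Cl2, 0 °C; non-aqueous work-up, used crude
Reagents that add atoms: triisopropylsilyl trifluoromethanesulfonate, CC(C)[Si](OS(=O)(=O)C(F)(F)F)(C(C)C)C(C)C
Why: Soft enolisation and O-silylation of the butenolide (silyl dienol ether formation) gives the 2-silyloxyfuran, the nucleophile for the vinylogous aldol.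

Step 20
Reactants: 27 triisopropyl[(3-{(E)-2-[(1R,2R,4S)-4-(TBS-oxy)-2,6,6-trimethyl-1,2-bis(TMS-oxy)cyclohexyl]ethenyl}furan-2-yl)oxy]silane; 14 (2E,4E,6E,8E)-11-[(4R)-4-(TBS-oxy)-2,6,6-trimethylcyclohex-1-en-1-yl]-2,9-dimethylundeca-2,4,6,8-tetraen-10-ynal
Product: 28 5-{(2E,4E,6E,8E)-1-hydroxy-11-[(4R)-4-(TBS-oxy)-2,6,6-trimethylcyclohex-1-en-1-yl]-2,9-dimethylundeca-2,4,6,8-tetraen-10-yn-1-yl}-3-{(E)-2-[(1R,2R,4S)-4-(TBS-oxy)-2,6,6-trimethyl-1,2-bis(TMS-oxy)cyclohexyl]ethenyl}furan-2(5H)-one (mixture of epimers at lactone C-5 and at the carbinol carbon)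
Conditions: BF3·OEt2 (1.1 equiv), CH2Cl2, −78 °C; then aq. NaHCO3
Reagents that add atoms: none
Why: In this vinylogous Mukaiyama aldol addition the BF3-activated aldehyde is attacked by furan C-5, the only unhindered nucleophilic terminus, and the two new stereocentres are formed unselectively because both are removed in the next step.

Step 21
Reactants: 28 the aldol adduct of step 20 (epimer mixture)
Product: 30 (5Z)-5-{(2E,4E,6E,8E)-11-[(4R)-4-(TBS-oxy)-2,6,6-trimethylcyclohex-1-en-1-yl]-2,9-dimethylundeca-2,4,6,8-tetraen-10-yn-1-ylidene}-3-{(E)-2-[(1R,2R,4S)-4-(TBS-oxy)-2,6,6-trimethyl-1,2-bis(TMS-oxy)cyclohexyl]ethenyl}furan-2(5H)-one, via methanesulfonate 29 (not isolated)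
Conditions: MsCl, Et3N, CH2Cl2, −40 °C; then DBU, −40 to 0 °C
Reagents that add atoms: none
Why: Sulfonylation then E1cB β-elimination through the furanolate gives the conjugated ylidene lactone, in which the Z isomer (side chain syn to the ring oxygen and away from H-4) is expected to predominate as the more stable one, and any E isomer can be separated or equilibrated with a trace of iodine.

Step 22
Reactants: 30 the tetrasilyl ether of step 21
Product: 31 (5Z)-5-{(2E,4E,6E,8E)-11-[(4R)-4-hydroxy-2,6,6-trimethylcyclohex-1-en-1-yl]-2,9-dimethylundeca-2,4,6,8-tetraen-10-yn-1-ylidene}-3-{(E)-2-[(1R,2R,4S)-1,2,4-trihydroxy-2,6,6-trimethylcyclohexyl]ethenyl}furan-2(5H)-one (CNP0163979.1)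
Conditions: HF·pyridine, pyridine, THF, 0 to 23 °C
Reagents that add atoms: none
Why: Fluoride-mediated desilylation with buffered HF·pyridine removes the two TBS and two TMS groups without the basic conditions that could open the ylidene lactone, and no stereocentre is affected.

## Compound list

1 | (4R,6R)-4-hydroxy-2,2,6-trimethylcyclohexan-1-one (actinol) | O=C1C(C)(C)C[C@H](O)C[C@H]1C | starting material
2 | (4R,6R)-4-(TBS-oxy)-2,2,6-trimethylcyclohexan-1-one | O=C1C(C)(C)C[C@H](O[Si](C)(C)C(C)(C)C)C[C@H]1C | intermediate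
3 | lithium (4R)-4-(TBS-oxy)-2,6,6-trimethylcyclohex-1-en-1-olate | CC1=C([O-])C(C)(C)C[C@H](O[Si](C)(C)C(C)(C)C)C1.[Li+] | intermediate
4 | (4R)-4-(TBS-oxy)-2,6,6-trimethylcyclohex-1-en-1-yl trifluoromethanesulfonate | CC1=C(OS(=O)(=O)C(F)(F)F)C(C)(C)C[C@H](O[Si](C)(C)C(C)(C)C)C1 | intermediate
5 | (2E)-3-methylpent-2-en-4-yn-1-ol | C#C/C(C)=C/CO | starting material
6 | (2E)-5-[(4R)-4-(TBS-oxy)-2,6,6-trimethylcyclohex-1-en-1-yl]-3-methylpent-2-en-4-yn-1-ol | CC1=C(C#C/C(C)=C/CO)C(C)(C)C[C@H](O[Si](C)(C)C(C)(C)C)C1 | intermediate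
7 | (2E)-5-[(4R)-4-(TBS-oxy)-2,6,6-trimethylcyclohex-1-en-1-yl]-3-methylpent-2-en-4-ynal | CC1=C(C#C/C(C)=C/C=O)C(C)(C)C[C@H](O[Si](C)(C)C(C)(C)C)C1 | intermediate
8 | ethyl (2E)-4-(diethoxyphosphoryl)but-2-enoate (triethyl 4-phosphonocrotonate) | CCOC(=O)/C=C/CP(=O)(OCC)OCC | starting material
9 | lithium salt of 8 (carbanion at C-4) | CCOC(=O)/C=C/[CH-]P(=O)(OCC)OCC.[Li+] | intermediate
10 | ethyl (2E,4E,6E)-9-[(4R)-4-(TBS-oxy)-2,6,6-trimethylcyclohex-1-en-1-yl]-7-methylnona-2,4,6-trien-8-ynoate | CC1=C(C#C/C(C)=C/C=C/C=C/C(=O)OCC)C(C)(C)C[C@H](O[Si](C)(C)C(C)(C)C)C1 | intermediate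
11 | (2E,4E,6E)-9-[(4R)-4-(TBS-oxy)-2,6,6-trimethylcyclohex-1-en-1-yl]-7-methylnona-2,4,6-trien-8-yn-1-ol | CC1=C(C#C/C(C)=C/C=C/C=C/CO)C(C)(C)C[C@H](O[Si](C)(C)C(C)(C)C)C1 | intermediate
12 | (2E,4E,6E)-9-[(4R)-4-(TBS-oxy)-2,6,6-trimethylcyclohex-1-en-1-yl]-7-methylnona-2,4,6-trien-8-ynal | CC1=C(C#C/C(C)=C/C=C/C=C/C=O)C(C)(C)C[C@H](O[Si](C)(C)C(C)(C)C)C1 | intermediate
13 | 2-(triphenylphosphoranylidene)propanal | CC(C=O)=P(c1ccccc1)(c1ccccc1)c1ccccc1 | starting material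
14 | (2E,4E,6E,8E)-11-[(4R)-4-(TBS-oxy)-2,6,6-trimethylcyclohex-1-en-1-yl]-2,9-dimethylundeca-2,4,6,8-tetraen-10-ynal | CC1=C(C#C/C(C)=C/C=C/C=C/C=C(C)/C=O)C(C)(C)C[C@H](O[Si](C)(C)C(C)(C)C)C1 | intermediate
15 | methyl (4R)-4-(TBS-oxy)-2,6,6-trimethylcyclohex-1-ene-1-carboxylate | CC1=C(C(=O)OC)C(C)(C)C[C@H](O[Si](C)(C)C(C)(C)C)C1 | intermediate
16 | [(4R)-4-(TBS-oxy)-2,6,6-trimethylcyclohex-1-en-1-yl]methanol | CC1=C(CO)C(C)(C)C[C@H](O[Si](C)(C)C(C)(C)C)C1 | intermediate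
17 | [(1S,4S,6S)-4-(TBS-oxy)-2,2,6-trimethyl-7-oxabicyclo[4.1.0]heptan-1-yl]methanol | OC[C@@]12C(C)(C)C[C@H](O[Si](C)(C)C(C)(C)C)C[C@]1(C)O2 | intermediate
18 | (1R,4S,6S)-4-(TBS-oxy)-2,2,6-trimethyl-7-oxabicyclo[4.1.0]heptane-1-carbaldehyde | O=C[C@@]12C(C)(C)C[C@H](O[Si](C)(C)C(C)(C)C)C[C@]1(C)O2 | intermediate
19 | tert-butyl{[(1S,4S,6S)-1-ethynyl-2,2,6-trimethyl-7-oxabicyclo[4.1.0]heptan-4-yl]oxy}dimethylsilane | C#C[C@@]12C(C)(C)C[C@H](O[Si](C)(C)C(C)(C)C)C[C@]1(C)O2 | intermediate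
20 | (1S,2R,4S)-4-(TBS-oxy)-1-ethynyl-2,6,6-trimethylcyclohexane-1,2-diol | C#C[C@@]1(O)C(C)(C)C[C@H](O[Si](C)(C)C(C)(C)C)C[C@@]1(C)O | intermediate
21 | (1S,2R,4S)-4-(TBS-oxy)-1-ethynyl-2,6,6-trimethyl-1,2-bis(TMS-oxy)cyclohexane | C#C[C@@]1(O[Si](C)(C)C)C(C)(C)C[C@H](O[Si](C)(C)C(C)(C)C)C[C@@]1(C)O[Si](C)(C)C | intermediate
22 | (1R,2R,4S)-4-(TBS-oxy)-2,6,6-trimethyl-1-[(E)-2-(tributylstannyl)ethenyl]-1,2-bis(TMS-oxy)cyclohexane | CCCC[Sn](CCCC)(CCCC)/C=C/[C@@]1(O[Si](C)(C)C)C(C)(C)C[C@H](O[Si](C)(C)C(C)(C)C)C[C@@]1(C)O[Si](C)(C)C | intermediate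
23 | furan-2(5H)-one | O=C1OCC=C1 | starting material
24 | trans-3,4-dibromooxolan-2-one (racemic, one enantiomer drawn) | O=C1OC[C@H](Br)[C@H]1Br | intermediate
25 | 3-bromofuran-2(5H)-one | O=C1OCC=C1Br | intermediate
26 | 3-{(E)-2-[(1R,2R,4S)-4-(TBS-oxy)-2,6,6-trimethyl-1,2-bis(TMS-oxy)cyclohexyl]ethenyl}furan-2(5H)-one | O=C1OCC=C1/C=C/[C@@]1(O[Si](C)(C)C)C(C)(C)C[C@H](O[Si](C)(C)C(C)(C)C)C[C@@]1(C)O[Si](C)(C)C | intermediate
27 | triisopropyl[(3-{(E)-2-[(1R,2R,4S)-4-(TBS-oxy)-2,6,6-trimethyl-1,2-bis(TMS-oxy)cyclohexyl]ethenyl}furan-2-yl)oxy]silane | CC(C)[Si](Oc1occc1/C=C/[C@@]1(O[Si](C)(C)C)C(C)(C)C[C@H](O[Si](C)(C)C(C)(C)C)C[C@@]1(C)O[Si](C)(C)C)(C(C)C)C(C)C | intermediate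
28 | aldol adduct: 5-(1-hydroxy-tetraenynyl)-3-alkenylfuran-2(5H)-one, full name in step 20 (epimer mixture at lactone C-5 and the carbinol carbon) | CC1=C(C#C/C(C)=C/C=C/C=C/C=C(C)/C(O)C2C=C(/C=C/[C@@]3(O[Si](C)(C)C)C(C)(C)C[C@H](O[Si](C)(C)C(C)(C)C)C[C@@]3(C)O[Si](C)(C)C)C(=O)O2)C(C)(C)C[C@H](O[Si](C)(C)C(C)(C)C)C1 | intermediate
29 | methanesulfonate of 28 (epimer mixture) | CC1=C(C#C/C(C)=C/C=C/C=C/C=C(C)/C(OS(C)(=O)=O)C2C=C(/C=C/[C@@]3(O[Si](C)(C)C)C(C)(C)C[C@H](O[Si](C)(C)C(C)(C)C)C[C@@]3(C)O[Si](C)(C)C)C(=O)O2)C(C)(C)C[C@H](O[Si](C)(C)C(C)(C)C)C1 | intermediate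
30 | tetrasilyl ether of the target (two TBS on the secondary and two TMS on the tertiary hydroxyls; Z ylidene), full name in step 21 | CC1=C(C#C/C(C)=C/C=C/C=C/C=C(C)/C=C2C=C(/C=C/[C@@]3(O[Si](C)(C)C)C(C)(C)C[C@H](O[Si](C)(C)C(C)(C)C)C[C@@]3(C)O[Si](C)(C)C)C(=O)O/2)C(C)(C)C[C@H](O[Si](C)(C)C(C)(C)C)C1 | intermediate
31 | (5Z)-5-{(2E,4E,6E,8E)-11-[(4R)-4-hydroxy-2,6,6-trimethylcyclohex-1-en-1-yl]-2,9-dimethylundeca-2,4,6,8-tetraen-10-yn-1-ylidene}-3-{(E)-2-[(1R,2R,4S)-1,2,4-trihydroxy-2,6,6-trimethylcyclohexyl]ethenyl}furan-2(5H)-one | CC1=C(C#C/C(C)=C/C=C/C=C/C=C(C)/C=C2C=C(/C=C/[C@@]3(O)C(C)(C)C[C@H](O)C[C@@]3(C)O)C(=O)O/2)C(C)(C)C[C@H](O)C1 | target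

## Totals and weak points

Total step count: 22. Longest linear sequence: 15 steps (steps 1, 2, 9–16, 18–22); the eastern branch (steps 3–8) and step 17 run in parallel.

Three steps most likely to fail:

Step 11 (syn-selective Sharpless epoxidation). The ring stereocentre may oppose the tartrate, and the hindered tetrasubstituted alkene reacts slowly. Fallback by substrate control: set out from triflate 4 and Sonogashira-couple it with trimethylsilylacetylene to give tert-butyldimethyl{[(1R)-3,5,5-trimethyl-4-[(trimethylsilyl)ethynyl]cyclohex-3-en-1-yl]oxy}silane F1. Remove both silyl groups with Bu4NF to give (1R)-4-ethynyl-3,5,5-trimethylcyclohex-3-en-1-ol F2. Epoxidise with VO(acac)2 and t-BuOOH, where the homoallylic hydroxyl binds vanadium and delivers oxygen to its own face, to give (1S,3S,6S)-6-ethynyl-1,5,5-trimethyl-7-oxabicyclo[4.1.0]heptan-3-ol F3. Silylation with TBSCl and imidazole comes back to the route at 19 and bypasses steps 9–13.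

Step 14 (epoxide hydrolysis). A cationic pathway could give the cis-diol or a ring-contracted ketone, and the TBS ether is only moderately acid-stable. Fallback with a titanium-templated carboxylate opening one stage earlier: set out from epoxy alcohol 17 and treat it with Ti(O-i-Pr)4 and benzoic acid, which delivers benzoate to the distal, methyl-bearing carbon with inversion. This gives (1R,2S,5S)-5-(TBS-oxy)-2-hydroxy-2-(hydroxymethyl)-1,3,3-trimethylcyclohexyl benzoate F4. Parikh–Doering oxidation of the primary alcohol gives (1R,2R,5S)-5-(TBS-oxy)-2-formyl-2-hydroxy-1,3,3-trimethylcyclohexyl benzoate F5. Ohira–Bestmann homologation gives (1R,2S,5S)-5-(TBS-oxy)-2-ethynyl-2-hydroxy-1,3,3-trimethylcyclohexyl benzoate F6, and continued K2CO3/MeOH methanolysis of the benzoate comes back to the route at 20.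

Step 20 (late-stage vinylogous aldol). In 27 the tertiary allylic silyloxy group at C-6 is conjugated to the electron-rich furan and could ionise under BF3, and the tetraenal is a weak electrophile. Fallback that keeps the same aldol bond but runs it on a simple nucleophile and attaches the triol ring last: set out from 25 and silylate it (i-Pr3SiOTf, Et3N) to 3-bromo-2-(triisopropylsilyloxy)furan F7. Add F7 to aldehyde 14 with BF3·OEt2 at −78 °C to give 3-bromo-5-{(2E,4E,6E,8E)-1-hydroxy-11-[(4R)-4-(TBS-oxy)-2,6,6-trimethylcyclohex-1-en-1-yl]-2,9-dimethylundeca-2,4,6,8-tetraen-10-yn-1-yl}furan-2(5H)-one F8. Convert F8 with MsCl and Et3N to its methanesulfonate F9 and eliminate with DBU to the (5Z)-3-bromo-5-ylidene lactone F10. Stille coupling of F10 with stannane 22 (Pd2(dba)3, AsPh3, CuI) comes back to the route at 30.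

Further compounds
F1 | step 11 | tert-butyldimethyl{[(1R)-3,5,5-trimethyl-4-[(trimethylsilyl)ethynyl]cyclohex-3-en-1-yl]oxy}silane | CC1=C(C#C[Si](C)(C)C)C(C)(C)C[C@H](O[Si](C)(C)C(C)(C)C)C1
F2 | step 11 | (1R)-4-ethynyl-3,5,5-trimethylcyclohex-3-en-1-ol | CC1=C(C#C)C(C)(C)C[C@H](O)C1
F3 | step 11 | (1S,3S,6S)-6-ethynyl-1,5,5-trimethyl-7-oxabicyclo[4.1.0]heptan-3-ol | C#C[C@@]12C(C)(C)C[C@H](O)C[C@]1(C)O2
F4 | step 14 | (1R,2S,5S)-5-(TBS-oxy)-2-hydroxy-2-(hydroxymethyl)-1,3,3-trimethylcyclohexyl benzoate | OC[C@@]1(O)C(C)(C)C[C@H](O[Si](C)(C)C(C)(C)C)C[C@@]1(C)OC(=O)c1ccccc1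
F5 | step 14 | (1R,2R,5S)-5-(TBS-oxy)-2-formyl-2-hydroxy-1,3,3-trimethylcyclohexyl benzoate | O=C[C@@]1(O)C(C)(C)C[C@H](O[Si](C)(C)C(C)(C)C)C[C@@]1(C)OC(=O)c1ccccc1
F6 | step 14 | (1R,2S,5S)-5-(TBS-oxy)-2-ethynyl-2-hydroxy-1,3,3-trimethylcyclohexyl benzoate | C#C[C@@]1(O)C(C)(C)C[C@H](O[Si](C)(C)C(C)(C)C)C[C@@]1(C)OC(=O)c1ccccc1
F7 | step 20 | 3-bromo-2-(triisopropylsilyloxy)furan | CC(C)[Si](Oc1occc1Br)(C(C)C)C(C)C
F8 | step 20 | 3-bromo-5-{(2E,4E,6E,8E)-1-hydroxy-11-[(4R)-4-(TBS-oxy)-2,6,6-trimethylcyclohex-1-en-1-yl]-2,9-dimethylundeca-2,4,6,8-tetraen-10-yn-1-yl}furan-2(5H)-one (epimer mixture) | CC1=C(C#C/C(C)=C/C=C/C=C/C=C(C)/C(O)C2C=C(Br)C(=O)O2)C(C)(C)C[C@H](O[Si](C)(C)C(C)(C)C)C1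
F9 | step 20 | methanesulfonate of F8 | CC1=C(C#C/C(C)=C/C=C/C=C/C=C(C)/C(OS(C)(=O)=O)C2C=C(Br)C(=O)O2)C(C)(C)C[C@H](O[Si](C)(C)C(C)(C)C)C1
F10 | step 20 | (5Z)-3-bromo-5-{(2E,4E,6E,8E)-11-[(4R)-4-(TBS-oxy)-2,6,6-trimethylcyclohex-1-en-1-yl]-2,9-dimethylundeca-2,4,6,8-tetraen-10-yn-1-ylidene}furan-2(5H)-one | CC1=C(C#C/C(C)=C/C=C/C=C/C=C(C)/C=C2C=C(Br)C(=O)O/2)C(C)(C)C[C@H](O[Si](C)(C)C(C)(C)C)C1
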